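The bond disconnected is C7a–C7b (cyclobuta[a]indene locants) between ring A and the cyclobutane. The cyclobutane C1–C2(Me2)–C2a–C7b maps atom for atom onto the cyclobutane of verbenone, so only its ring CH2 (C7b) has to be joined to ring A carbon C7a. A palladium-catalysed intramolecular C(sp3)–H arylation does this in one operation: it closes the cyclopentane (C3a–C3–C2a–C7b–C7a) and sets the C7b stereocentre from C2a. Its precursor is a 7-methoxy-2,2-dimethyl-2H-chromen-5-yl triflate bearing at C6 the cis-(3-methoxycarbonyl-2,2-dimethylcyclobutyl)methyl group; the ester is later exchanged for the catechol by decarboxylative arylation.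

Key step: step 12

Assumption: (1R,5R)-(+)-verbenone is taken as purchasable and is the enantiomer required, because the carboxyl group made in the haloform step (on the former C5 of verbenone) becomes benzylic C3, whereas (1S,5S)-verbenone carried through the same sequence would give the antipode; the keto acid is esterified before the haloform step because the free 1,3-diacid would be meso.

Step 1
Reactants: 1 (1R,5R)-(+)-verbenone
Product: 2 (1R,3S)-3-acetyl-2,2-dimethylcyclobutane-1-carboxylic acid (cis)
Conditions: RuCl3·xH2O (2 mol %), NaIO4 (4.1 equiv), EtOAc/MeCN/H2O, rt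
Reagents that add atoms: sodium periodate, [Na+].[O-]I(=O)(=O)=O; water, O
Why: RuO4 generated in situ cleaves the enone C=C (oxidative alkene cleavage) and the α-keto acid so formed loses CO2 oxidatively, so the former C4 becomes the acetyl carbon and C2 the carboxyl carbon while the two ring stereocentres, and with them the cis arrangement, are not touched.

Step 2
Reactants: 2 (1R,3S)-3-acetyl-2,2-dimethylcyclobutane-1-carboxylic acid
Product: 3 methyl (1R,3S)-3-acetyl-2,2-dimethylcyclobutane-1-carboxylate
Conditions: Me3SiCHN2 (1.2 equiv), PhMe/MeOH, 0 °C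
Reagents that add atoms: trimethylsilyldiazomethane, C[Si](C)(C)C=[N+]=[N-]
Why: Esterification with a diazoalkane under neutral conditions masks the existing carboxyl group without base that could epimerise the carbon next to the ketone, and it must precede step 3 because the free 1,3-diacid would be meso.

Step 3
Reactants: 3 methyl (1R,3S)-3-acetyl-2,2-dimethylcyclobutane-1-carboxylate
Product: 4 (1S,3R)-3-(methoxycarbonyl)-2,2-dimethylcyclobutane-1-carboxylic acid (cis)
Conditions: Br2, NaOH, H2O/1,4-dioxane, −5 to 0 °C; then NaHSO3, HCl (pH 2)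
Reagents that add atoms: sodium hydroxide, [Na+].[OH-]
Why: Lieben haloform reaction: hypobromite tribrominates the methyl group of the ketone through its methyl enolate and hydroxide then cleaves the CBr3 group, which leaves a carboxyl group on the former C5 of verbenone with retention, the hindered methyl ester being slow to saponify in cold dilute alkali.

Step 4
Reactants: 4 (1S,3R)-3-(methoxycarbonyl)-2,2-dimethylcyclobutane-1-carboxylic acid
Product: 5 methyl (1R,3S)-3-(hydroxymethyl)-2,2-dimethylcyclobutane-1-carboxylate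
Conditions: BH3·SMe2 (1.3 equiv), THF, 0 °C to rt; MeOH quench
Reagents that add atoms: none
Why: Borane reduces a carboxylic acid far faster than an ester (chemoselective acyloxyborane reduction), so only the new carboxyl group becomes CH2OH and no stereocentre is involved.

Step 5
Reactants: 5 methyl (1R,3S)-3-(hydroxymethyl)-2,2-dimethylcyclobutane-1-carboxylate
Product: 6 methyl (1R,3S)-3-(iodomethyl)-2,2-dimethylcyclobutane-1-carboxylate
Conditions: I2, PPh3, imidazole, CH2Cl2, 0 °C to rt
Reagents that add atoms: iodine, II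
Why: Appel-type iodination: the alkoxyphosphonium ion is displaced by iodide in an SN2 reaction at the primary carbon, one atom away from the ring stereocentre.

Step 6
Reactants: 6 methyl (1R,3S)-3-(iodomethyl)-2,2-dimethylcyclobutane-1-carboxylate; 7 2-bromo-1,3-dimethoxybenzene
Product: 9 methyl (1R,3R)-3-[(2,6-dimethoxyphenyl)methyl]-2,2-dimethylcyclobutane-1-carboxylate, via alkylzinc iodide 8 (not isolated)
Conditions: Zn dust, LiCl, THF, 40 °C; then 7, Pd(OAc)2 (2 mol %), 2-dicyclohexylphosphino-2',6'-dimethoxybiphenyl (4 mol %), THF, 60 °C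
Reagents that add atoms: none
Why: Negishi coupling: LiCl-assisted zinc insertion gives a primary alkylzinc that tolerates the ester, and a palladium catalyst with a bulky biarylphosphine couples it with the di-ortho-substituted aryl bromide faster than β-hydride elimination; the ring stereocentres do not take part.

Step 7
Reactants: 9 methyl (1R,3R)-3-[(2,6-dimethoxyphenyl)methyl]-2,2-dimethylcyclobutane-1-carboxylate
Product: 11 methyl (1R,3R)-3-[(4-hydroxy-2,6-dimethoxyphenyl)methyl]-2,2-dimethylcyclobutane-1-carboxylate, via arylboronate 10 (not isolated)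
Conditions: [Ir(OMe)(1,5-cyclooctadiene)]2 (1.5 mol %), 4,4'-di-tert-butyl-2,2'-bipyridine (3 mol %), B2pin2 (1.0 equiv), THF, 80 °C; then KHSO5 (as 2KHSO5·KHSO4·K2SO4), acetone/H2O, rt
Reagents that add atoms: bis(pinacolato)diboron, CC1(C)OB(OC1(C)C)B1OC(C)(C)C(C)(C)O1 (boryl group of 10); potassium peroxymonosulfate, [K+].[O-]S(=O)(=O)OO (phenol oxygen)
Why: Iridium-catalysed arene C–H borylation is governed by sterics, so only the ring C–H para to the alkyl group, the one position not flanked by a substituent, is borylated, and oxidation of the C–B bond with peroxymonosulfate gives the phenol.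

Step 8
Reactants: 11 methyl (1R,3R)-3-[(4-hydroxy-2,6-dimethoxyphenyl)methyl]-2,2-dimethylcyclobutane-1-carboxylate; 12 3-methylbut-2-enoic acid
Product: 13 methyl (1R,3R)-3-[(5,7-dimethoxy-2,2-dimethyl-4-oxo-3,4-dihydro-2H-chromen-6-yl)methyl]-2,2-dimethylcyclobutane-1-carboxylate
Conditions: 12 (1.2 equiv), P2O5 in CH3SO3H, 60–70 °C
Reagents that add atoms: none
Why: Friedel–Crafts acylation ortho to the phenol followed by oxa-Michael ring closure gives the 2,2-dimethylchroman-4-one, and since the two ortho positions are equivalent by symmetry only one regioisomer can form.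

Step 9
Reactants: 13 methyl (1R,3R)-3-[(5,7-dimethoxy-2,2-dimethyl-4-oxo-3,4-dihydro-2H-chromen-6-yl)methyl]-2,2-dimethylcyclobutane-1-carboxylate
Product: 14 methyl (1R,3R)-3-[(5-hydroxy-7-methoxy-2,2-dimethyl-4-oxo-3,4-dihydro-2H-chromen-6-yl)methyl]-2,2-dimethylcyclobutane-1-carboxylate
Conditions: BCl3 (1.5 equiv), CH2Cl2, −78 to 0 °C; aqueous work-up
Reagents that add atoms: none
Why: Chelation-controlled ether cleavage: BCl3 bound to the C4 carbonyl reaches only the peri 5-methoxy group through a six-membered chelate, so the 7-methoxy group and the methyl ester stay intact.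

Step 10
Reactants: 14 methyl (1R,3R)-3-[(5-hydroxy-7-methoxy-2,2-dimethyl-4-oxo-3,4-dihydro-2H-chromen-6-yl)methyl]-2,2-dimethylcyclobutane-1-carboxylate
Product: 15 methyl (1R,3R)-3-{[7-methoxy-2,2-dimethyl-4-oxo-5-(trifluoromethanesulfonyloxy)-3,4-dihydro-2H-chromen-6-yl]methyl}-2,2-dimethylcyclobutane-1-carboxylate
Conditions: Tf2O (1.3 equiv), pyridine, CH2Cl2, 0 °C to rt
Reagents that add atoms: trifluoromethanesulfonic anhydride, O=S(=O)(OS(=O)(=O)C(F)(F)F)C(F)(F)F
Why: O-Sulfonylation of the phenol with triflic anhydride and pyridine; it is placed before the reduction so that no ortho-quinone methide can form from a free 5-hydroxy chromanol.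

Step 11
Reactants: 15 methyl (1R,3R)-3-{[7-methoxy-2,2-dimethyl-4-oxo-5-(trifluoromethanesulfonyloxy)-3,4-dihydro-2H-chromen-6-yl]methyl}-2,2-dimethylcyclobutane-1-carboxylate
Product: 17 methyl (1R,3R)-3-{[7-methoxy-2,2-dimethyl-5-(trifluoromethanesulfonyloxy)-2H-chromen-6-yl]methyl}-2,2-dimethylcyclobutane-1-carboxylate, via chroman-4-ol 16 (not isolated)
Conditions: NaBH4, MeOH/THF, 0 °C; work-up, then p-TsOH·H2O (5 mol %), PhMe, 80 °C
Reagents that add atoms: none
Why: Hydride reduction of the ketone followed by acid-catalysed E1 dehydration through a benzylic cation stabilised by O1 and the 7-methoxy group gives the 2H-chromene, with ester, triflate and cyclobutane unaffected.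

Step 12
Reactants: 17 methyl (1R,3R)-3-{[7-methoxy-2,2-dimethyl-5-(trifluoromethanesulfonyloxy)-2H-chromen-6-yl]methyl}-2,2-dimethylcyclobutane-1-carboxylate
Product: 18 all-cis tetracyclic methyl ester, (1R,2aS,7bR) in cyclobuta[a]indene locants: CO2Me at C1, CMe2 at C2, cis ring-fusion hydrogens at C2a and C7b, OMe at C4, 2,2-dimethyl-2H-pyran fused through O–C6 and CH=CH–C7
Conditions: Pd(OAc)2 (10 mol %), P(C6H11)3·HBF4 (20 mol %), CsO2CCMe3 (1.5 equiv), mesitylene, 140 °C, Ar
Reagents that add atoms: none
Why: Oxidative addition of the C7a–OTf bond to zerovalent palladium bearing P(C6H11)3 gives an arylpalladium species that binds pivalate; concerted metalation–deprotonation then removes the C7b hydrogen on the tether face through a six-membered palladacycle (Pd, C7a, C3a, C3, C2a, C7b), and C–C reductive elimination forms C7a–C7b. The closest known reaction type is the palladium-catalysed intramolecular C(sp3)–H arylation of aryl halides and triflates that turns 2-alkylaryl electrophiles into indanes, including cases at methylene groups of strained rings. The cyclopentane C3a–C3–C2a–C7b–C7a is closed by this reductive elimination, a contraction of the six-membered palladacycle (5-exo in ring terms). The new stereocentre C7b is controlled by C2a: only the hydrogen cis to the CH2–aryl tether can reach palladium, and only a cis-fused bicyclo[3.2.0]heptane is attainable. The step needs site selectivity for the ring CH2 over C2a–H (five-membered palladacycle at a tertiary carbon, leading to a spiro benzocyclobutene), the C2 methyl groups (seven-membered palladacycle) and C1–H; the cis ester secures the last point, since it holds C1–H on the face opposite to palladium, which also leaves the C7b–Pd intermediate without a syn β-hydrogen. Epimerisation at C1 by the base would be harmless because that centre is reset in step 16.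

Step 13
Reactants: 18 all-cis tetracyclic methyl ester
Product: 19 tetracyclic carboxylic acid, (1R,2aS,7bR), CO2H at C1, otherwise as 18
Conditions: LiOH·H2O (5 equiv), THF/MeOH/H2O, 50 °C; then 1 M HCl to pH 3, 0 °C
Reagents that add atoms: lithium hydroxide, [Li+].[OH-]
Why: Saponification of the methyl ester; partial epimerisation at C1 would not matter because C1 becomes a radical in step 16.

Step 14
Reactants: 19 tetracyclic carboxylic acid
Product: 20 1,3-dioxoisoindolin-2-yl ester of acid 19 (N-acyloxyphthalimide at C1)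
Conditions: N-hydroxyphthalimide, N,N'-diisopropylcarbodiimide, DMAP (10 mol %), CH2Cl2, rt
Reagents that add atoms: N-hydroxyphthalimide, ON1C(=O)c2ccccc2C1=O
Why: Carbodiimide-mediated esterification (Steglich type) turns the acid into a redox-active N-acyloxyphthalimide.

Step 15
Reactants: 21 4-bromobenzene-1,2-diol
Product: 22 4-bromo-1,2-bis(tert-butyldimethylsilyloxy)benzene
Conditions: TBSCl (2.4 equiv), imidazole, DMF, rt
Reagents that add atoms: tert-butyldimethylsilyl chloride, CC(C)(C)[Si](C)(C)Cl
Why: Silylation of both phenols with a silyl chloride and imidazole gives a catechol protection that survives aryllithium and arylzinc formation and is later removed by fluoride without touching the chromene.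

Step 16
Reactants: 20 N-acyloxyphthalimide of acid 19; 22 4-bromo-1,2-bis(tert-butyldimethylsilyloxy)benzene
Product: 25 bis-silyl ether of the target, (1S,2aS,7bR), 3,4-bis(tert-butyldimethylsilyloxy)phenyl at C1 trans to the C7b–C7a bond, via aryllithium 23 (not isolated), via arylzinc chloride 24 (not isolated)
Conditions: 22 (3 equiv), n-BuLi, THF, −78 °C; ZnCl2, THF, −78 °C to rt; then 20, NiCl2(MeOCH2CH2OMe) (20 mol %), 4,4'-di-tert-butyl-2,2'-bipyridine (40 mol %), THF/DMF, rt
Reagents that add atoms: none
Why: Nickel-catalysed decarboxylative Negishi-type arylation of a redox-active ester: single-electron reduction releases CO2 and phthalimide anion and leaves a C1 cyclobutyl radical, which the aryl–nickel species captures on the convex face, opposite ring A on the neighbouring C7b, so that reductive elimination places the aryl group trans to the C7b–C7a bond (1S).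

Step 17
Reactants: 25 bis-silyl ether of the target
Product: 26 CNP0207533.1, (1S,2aS,7bR)-configured catechol
Conditions: Bu4NF (2.5 equiv), AcOH (3 equiv), THF, 0 °C, Ar
Reagents that add atoms: none
Why: Fluoride-induced desilylation of the aryl silyl ethers, buffered with acetic acid so that the catechol is not exposed to base and air, leaves the chromene, the methyl ether and all stereocentres untouched.

Compound list
1 | (1R,5R)-(+)-verbenone | CC1=CC(=O)[C@@H]2C[C@H]1C2(C)C | starting material
2 | (1R,3S)-3-acetyl-2,2-dimethylcyclobutane-1-carboxylic acid | CC(=O)[C@H]1C[C@@H](C(=O)O)C1(C)C | intermediate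
3 | methyl (1R,3S)-3-acetyl-2,2-dimethylcyclobutane-1-carboxylate | CC(=O)[C@H]1C[C@@H](C(=O)OC)C1(C)C | intermediate
4 | (1S,3R)-3-(methoxycarbonyl)-2,2-dimethylcyclobutane-1-carboxylic acid | OC(=O)[C@H]1C[C@@H](C(=O)OC)C1(C)C | intermediate
5 | methyl (1R,3S)-3-(hydroxymethyl)-2,2-dimethylcyclobutane-1-carboxylate | OC[C@H]1C[C@@H](C(=O)OC)C1(C)C | intermediate
6 | methyl (1R,3S)-3-(iodomethyl)-2,2-dimethylcyclobutane-1-carboxylate | IC[C@H]1C[C@@H](C(=O)OC)C1(C)C | intermediate
7 | 2-bromo-1,3-dimethoxybenzene | COc1cccc(OC)c1Br | starting material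
8 | {[(1S,3R)-3-(methoxycarbonyl)-2,2-dimethylcyclobutyl]methyl}zinc iodide | I[Zn]C[C@H]1C[C@@H](C(=O)OC)C1(C)C | intermediate, not isolated
9 | methyl (1R,3R)-3-[(2,6-dimethoxyphenyl)methyl]-2,2-dimethylcyclobutane-1-carboxylate | COc1cccc(OC)c1C[C@H]1C[C@@H](C(=O)OC)C1(C)C | intermediate
10 | methyl (1R,3R)-3-{[2,6-dimethoxy-4-(4,4,5,5-tetramethyl-1,3,2-dioxaborolan-2-yl)phenyl]methyl}-2,2-dimethylcyclobutane-1-carboxylate | COc1cc(B2OC(C)(C)C(C)(C)O2)cc(OC)c1C[C@H]1C[C@@H](C(=O)OC)C1(C)C | intermediate, not isolated
11 | methyl (1R,3R)-3-[(4-hydroxy-2,6-dimethoxyphenyl)methyl]-2,2-dimethylcyclobutane-1-carboxylate | COc1cc(O)cc(OC)c1C[C@H]1C[C@@H](C(=O)OC)C1(C)C | intermediate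
12 | 3-methylbut-2-enoic acid | CC(C)=CC(O)=O | starting material
13 | methyl (1R,3R)-3-[(5,7-dimethoxy-2,2-dimethyl-4-oxo-3,4-dihydro-2H-chromen-6-yl)methyl]-2,2-dimethylcyclobutane-1-carboxylate | COc1cc2OC(C)(C)CC(=O)c2c(OC)c1C[C@H]1C[C@@H](C(=O)OC)C1(C)C | intermediate
14 | methyl (1R,3R)-3-[(5-hydroxy-7-methoxy-2,2-dimethyl-4-oxo-3,4-dihydro-2H-chromen-6-yl)methyl]-2,2-dimethylcyclobutane-1-carboxylate | COc1cc2OC(C)(C)CC(=O)c2c(O)c1C[C@H]1C[C@@H](C(=O)OC)C1(C)C | intermediate
15 | methyl (1R,3R)-3-{[7-methoxy-2,2-dimethyl-4-oxo-5-(trifluoromethanesulfonyloxy)-3,4-dihydro-2H-chromen-6-yl]methyl}-2,2-dimethylcyclobutane-1-carboxylate | COc1cc2OC(C)(C)CC(=O)c2c(OS(=O)(=O)C(F)(F)F)c1C[C@H]1C[C@@H](C(=O)OC)C1(C)C | intermediate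
16 | methyl (1R,3R)-3-{[4-hydroxy-7-methoxy-2,2-dimethyl-5-(trifluoromethanesulfonyloxy)-3,4-dihydro-2H-chromen-6-yl]methyl}-2,2-dimethylcyclobutane-1-carboxylate (C4 epimers) | COc1cc2OC(C)(C)CC(O)c2c(OS(=O)(=O)C(F)(F)F)c1C[C@H]1C[C@@H](C(=O)OC)C1(C)C | intermediate, not isolated
17 | methyl (1R,3R)-3-{[7-methoxy-2,2-dimethyl-5-(trifluoromethanesulfonyloxy)-2H-chromen-6-yl]methyl}-2,2-dimethylcyclobutane-1-carboxylate | COc1cc2c(c(OS(=O)(=O)C(F)(F)F)c1C[C@H]1C[C@@H](C(=O)OC)C1(C)C)C=CC(C)(C)O2 | intermediate
18 | all-cis tetracyclic methyl ester, (1R,2aS,7bR) in cyclobuta[a]indene locants, CO2Me at C1 | COc1cc2c(c3c1C[C@H]1[C@@H]3[C@@H](C(=O)OC)C1(C)C)C=CC(C)(C)O2 | intermediate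
19 | tetracyclic carboxylic acid, (1R,2aS,7bR), CO2H at C1 | COc1cc2c(c3c1C[C@H]1[C@@H]3[C@@H](C(O)=O)C1(C)C)C=CC(C)(C)O2 | intermediate
20 | 1,3-dioxoisoindolin-2-yl ester of acid 19 | COc1cc2c(c3c1C[C@H]1[C@@H]3[C@@H](C(=O)ON3C(=O)c4ccccc4C3=O)C1(C)C)C=CC(C)(C)O2 | intermediate
21 | 4-bromobenzene-1,2-diol | Oc1ccc(Br)cc1O | starting material
22 | 4-bromo-1,2-bis(tert-butyldimethylsilyloxy)benzene | CC(C)(C)[Si](C)(C)Oc1ccc(Br)cc1O[Si](C)(C)C(C)(C)C | intermediate
23 | 3,4-bis(tert-butyldimethylsilyloxy)phenyllithium | [Li]c1ccc(O[Si](C)(C)C(C)(C)C)c(O[Si](C)(C)C(C)(C)C)c1 | intermediate, not isolated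
24 | 3,4-bis(tert-butyldimethylsilyloxy)phenylzinc chloride | Cl[Zn]c1ccc(O[Si](C)(C)C(C)(C)C)c(O[Si](C)(C)C(C)(C)C)c1 | intermediate, not isolated
25 | bis(tert-butyldimethylsilyl) ether of the target, (1S,2aS,7bR), aryl at C1 trans to the C7b–C7a bond | COc1cc2c(c3c1C[C@H]1[C@@H]3[C@H](c3ccc(O[Si](C)(C)C(C)(C)C)c(O[Si](C)(C)C(C)(C)C)c3)C1(C)C)C=CC(C)(C)O2 | intermediate
26 | CNP0207533.1, (1S,2aS,7bR) in cyclobuta[a]indene locants, 3,4-dihydroxyphenyl at C1 | COc1cc2c(c3c1C[C@H]1[C@@H]3[C@H](c3ccc(O)c(O)c3)C1(C)C)C=CC(C)(C)O2 | target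

Total step count: 17. Longest linear sequence: 16 steps (steps 1–14, 16 and 17, from 1); step 15 is the only side branch.

Steps most likely to fail

1. Step 12. Cleavage of the S–O bond of the triflate by carboxylate, reduction of the C–O bond, or failure of the metalation on the crowded tether face may outrun ring closure. The fallback replaces C–H cleavage by carbopalladation of an alkene and sets out from 17. The ester is deprotonated at C1 (LiN(i-Pr)2, THF, −78 °C) and selenenylated with PhSeBr to give the α-phenylselanyl ester F1. Oxidation (H2O2, pyridine, CH2Cl2, 0 °C) and selenoxide syn-elimination, which is possible only toward C7b, give the cyclobut-1-ene-1-carboxylate F2. An intramolecular reductive Heck reaction (Pd(OAc)2, PPh3, HCO2Na, DMF, 70 °C) should then join C7a to C7b by 5-exo carbopalladation on the tether face, with formate reducing the C1–palladium bond. The route is rejoined at the C1 epimer of 18, which would serve equally from step 13 on.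

2. Step 16. Capture of the hindered C1 radical by nickel may be slow, so that reduction, dimerisation or addition of the radical to the chromene alkene competes, and transmetalation from the electron-rich arylzinc may be incomplete. The fallback uses photoredox/nickel dual catalysis on the free acid, with no activated ester and no organozinc, and sets out from 19. Acid 19 and aryl bromide 22 are irradiated with blue light in the presence of 4CzIPN (2 mol %), NiCl2(MeOCH2CH2OMe) (10 mol %), 4,4'-di-tert-butyl-2,2'-bipyridine and Cs2CO3 in DMF at rt. The carboxylate is oxidised to the same C1 radical, which is arylated on the convex face, and the route is rejoined at 25 with step 14 omitted.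

3. Step 6. Oxidative addition and transmetalation at the di-ortho-substituted bromide may be slow enough for β-hydride elimination or protonation of the alkylzinc to dominate. The fallback forms the aryl–carbon bond by polar addition and sets out from 5. Oxidation (TEMPO (cat.), PhI(OAc)2, CH2Cl2, rt) gives the aldehyde F3. 1,3-Dimethoxybenzene is lithiated between its methoxy groups (n-BuLi, THF, 0 °C) to 2,6-dimethoxyphenyllithium F4, which adds to F3 at −78 °C, the aldehyde reacting far faster than the ester, to give the carbinol F5. Ionic hydrogenation (Et3SiH, CF3CO2H, CH2Cl2, −20 °C) removes the benzylic hydroxyl group, and the route is rejoined at 9.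

Further compounds
F1 | step 12 | methyl 3-{[7-methoxy-2,2-dimethyl-5-(trifluoromethanesulfonyloxy)-2H-chromen-6-yl]methyl}-2,2-dimethyl-1-(phenylselanyl)cyclobutane-1-carboxylate (tether carbon as in 17, C1 epimers) | COc1cc2c(c(OS(=O)(=O)C(F)(F)F)c1C[C@H]1CC([Se]c3ccccc3)(C(=O)OC)C1(C)C)C=CC(C)(C)O2
F2 | step 12 | methyl 3-{[7-methoxy-2,2-dimethyl-5-(trifluoromethanesulfonyloxy)-2H-chromen-6-yl]methyl}-4,4-dimethylcyclobut-1-ene-1-carboxylate (tether carbon as in 17) | COc1cc2c(c(OS(=O)(=O)C(F)(F)F)c1C[C@H]1C=C(C(=O)OC)C1(C)C)C=CC(C)(C)O2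
F0 | step 16 | none | none
F3 | step 6 | methyl (1R,3S)-3-formyl-2,2-dimethylcyclobutane-1-carboxylate | O=C[C@H]1C[C@@H](C(=O)OC)C1(C)C
F4 | step 6 | 2,6-dimethoxyphenyllithium | [Li]c1c(OC)cccc1OC
F5 | step 6 | methyl (1R,3S)-3-[(2,6-dimethoxyphenyl)(hydroxy)methyl]-2,2-dimethylcyclobutane-1-carboxylate (carbinol epimers) | COc1cccc(OC)c1C(O)[C@H]1C[C@@H](C(=O)OC)C1(C)C
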